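**Retrosynthetic overview**
1. Endgame: the 3-methylbut-2-enoate is put on last (Steglich) onto 24, after removal of an arene pivalate and a side-chain TBS ether.
2. Ring B (quinone ring, C1–C4 on C4a/C8a of benzenoid ring A) is formed last, by ring expansion of a benzocyclobutenone. A four-membered ring with a temporary C1–C4 bond, absent from the target, is built on ring A and then fragmented.
3. Key event: thermal 4π opening of that bond to a dienylketene, 6π closure making the C3–C4 bond (alkenyl CH2 to ketene carbon), then oxidation to the quinone. Enabling feature: C1 and C4 sit on the adjacent arene carbons C8a and C4a, so they can be tied together as a benzocyclobutenedione, and C2=C3 with the side chain on C2 is a 1,1-disubstituted alkene that can arrive as an alkenyllithium.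
4. The precursor comes from 1,2-addition of (S)-alkenyllithium 18 to dione 9; 9 comes from 2-bromo-1,4-dimethoxybenzene by aryne/ketene acetal [2+2] (ring order: A purchased, four-membered ring, then B).
5. The single stereocentre is set by allylboration of 2-bromoacrolein and carried through unchanged; the prenyl terminus comes from cross-metathesis.

Key step: step 10

Remark: the target is the (S)-enantiomer (alkannin series); since O > sp2 carbon > CH2 > H holds at the carbinol carbon at every stage, the descriptor stays S from 14 to 26. Naphthoquinone numbering is used throughout (ring A = C5–C8, ring B = C1–C4).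

**Step 1**
Reactants: 1 2-bromo-1,4-dimethoxybenzene; 2 1,1-diethoxyethene
Product: 5 2,5-dimethoxybicyclo[4.2.0]octa-1,3,5-trien-7-one, via 3,6-dimethoxybenzyne 3 (not isolated), via diethyl ketal 4 (not isolated)
Conditions: NaNH2 (2 equiv), 2 (3 equiv), THF, reflux; then 1 M HCl, THF, rt
Reagents that add atoms: water, O
Why: Dehydrobromination gives the aryne flanked by both methoxy groups, which undergoes [2+2] cycloaddition with the ketene acetal (aryne/ketene acetal benzocyclobutenone synthesis), and acid hydrolysis of the ketal releases the ketone.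

**Step 2**
Reactants: 5 2,5-dimethoxybicyclo[4.2.0]octa-1,3,5-trien-7-one
Product: 6 5-hydroxy-2-methoxybicyclo[4.2.0]octa-1,3,5-trien-7-one
Conditions: BBr3 (1.05 equiv), CH2Cl2, −78 → −20 °C; H2O work-up
Reagents that add atoms: none
Why: Lewis-acid ether cleavage in which BBr3 bound to the ketone oxygen activates the conjugated, ortho-acyl methoxy group (a vinylogous ester) for bromide attack while the aryloxyborane formed disfavours a second cleavage; the regioisomeric monophenol, if formed, would converge on the same dione 9 in step 4.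

**Step 3**
Reactants: 6 5-hydroxy-2-methoxybicyclo[4.2.0]octa-1,3,5-trien-7-one
Product: 7 2-methoxy-7-oxobicyclo[4.2.0]octa-1,3,5-trien-5-yl pivalate
Conditions: PivCl, Et3N, DMAP (cat.), CH2Cl2, 0 °C
Reagents that add atoms: pivaloyl chloride, CC(C)(C)C(=O)Cl
Why: O-acylation of the phenol gives an ester that should survive radical bromination, the organolithium at −78 °C and the thermolysis, and it turns this oxygen into a poor π-donor, which is needed for step 9.

**Step 4**
Reactants: 7 2-methoxy-7-oxobicyclo[4.2.0]octa-1,3,5-trien-5-yl pivalate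
Product: 9 2-methoxy-7,8-dioxobicyclo[4.2.0]octa-1,3,5-trien-5-yl pivalate, via gem-dibromide 8 (not isolated)
Conditions: NBS (2.2 equiv), AIBN (cat.), PhCF3, 85 °C; then AgO2CCF3 (2.2 equiv), MeCN/H2O, rt
Reagents that add atoms: water, O
Why: Wohl–Ziegler dibromination of the doubly activated (benzylic, α-keto) CH2 followed by silver-assisted hydrolysis of the gem-dibromide is the standard passage from benzocyclobutenones to benzocyclobutenediones.

**Step 5**
Reactants: 10 acrolein
Product: 12 2-bromoacrolein, via 2,3-dibromopropanal 11 (not isolated)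
Conditions: Br2, CH2Cl2, −78 → 0 °C; then Et3N, 0 °C
Reagents that add atoms: bromine, BrBr
Why: Bromine addition to the alkene followed by base-induced loss of HBr from the α-bromo aldehyde gives the 2-bromo enal.

**Step 6**
Reactants: 12 2-bromoacrolein; 13 B-allyldiisopinocampheylborane derived from (+)-α-pinene, d-Ipc2B(allyl)
Product: 14 (S)-2-bromohexa-1,5-dien-3-ol
Conditions: 13 (1.1 equiv), Et2O, −100 → −78 °C; then 3 M NaOH, 30% H2O2, 0 °C → rt
Reagents that add atoms: none
Why: Brown allylboration through a chair six-membered transition state, in which the (+)-α-pinene-derived reagent delivers allyl to the si face of the aldehyde, which for an aldehyde whose substituent outranks allyl (as with benzaldehyde) corresponds to the (S)-carbinol.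

**Step 7**
Reactants: 14 (S)-2-bromohexa-1,5-dien-3-ol
Product: 15 (S)-(2-bromohexa-1,5-dien-3-yloxy)(tert-butyl)dimethylsilane
Conditions: TBSCl, imidazole, DMF, rt
Reagents that add atoms: tert-butyldimethylsilyl chloride, CC(C)(C)[Si](C)(C)Cl
Why: Standard silylation gives an ether that tolerates t-BuLi, the ruthenium carbene and heating, without touching the C–O bond of the stereocentre.

**Step 8**
Reactants: 15 (S)-(2-bromohexa-1,5-dien-3-yloxy)(tert-butyl)dimethylsilane; 16 2-methylbut-2-ene
Product: 17 (S)-(2-bromo-6-methylhepta-1,5-dien-3-yloxy)(tert-butyl)dimethylsilane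
Conditions: second-generation Grubbs catalyst (H2IMes)(PCy3)Cl2Ru=CHPh (5 mol%), 16 (excess, co-solvent), CH2Cl2, 40 °C
Reagents that add atoms: none
Why: Olefin cross-metathesis of the terminal alkene with 2-methylbut-2-ene installs the isopropylidene terminus, while the 1,1-disubstituted vinyl bromide is inert towards the ruthenium carbene.

**Step 9**
Reactants: 17 (S)-(2-bromo-6-methylhepta-1,5-dien-3-yloxy)(tert-butyl)dimethylsilane; 9 2-methoxy-7,8-dioxobicyclo[4.2.0]octa-1,3,5-trien-5-yl pivalate
Product: 19 7-hydroxy-2-methoxy-8-oxo-7-[(3S)-3-(tert-butyldimethylsilyloxy)-6-methylhepta-1,5-dien-2-yl]bicyclo[4.2.0]octa-1,3,5-trien-5-yl pivalate (both epimers at C7), via alkenyllithium 18 (not isolated)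
Conditions: t-BuLi (2.0 equiv), Et2O, −78 °C; cannulated into 9 (1.1 equiv), THF, −78 °C; H2O/THF quench at −78 °C
Reagents that add atoms: none
Why: Bromine–lithium exchange then 1,2-addition to the more electrophilic carbonyl of the dione: the carbonyl on the arene carbon ortho to OMe is a vinylogous ester, whereas the one ortho to the weakly donating pivaloyloxy group stays ketone-like (the regiochemistry known for additions to 3-alkoxybenzocyclobutenediones); the new carbinol centre forms without control, which is irrelevant because it becomes sp2 in step 10.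

**Step 10**
Reactants: 19 the 7-alkenyl-7-hydroxybenzocyclobutenone from step 9
Product: 22 5-methoxy-8-(pivaloyloxy)-2-[(1S)-1-(tert-butyldimethylsilyloxy)-4-methylpent-3-en-1-yl]naphthalene-1,4-dione, via dienylketene 20 (not isolated), via hydroquinone 21 (not isolated)
Conditions: degassed p-xylene, 138 °C, argon; then Ag2O, Et2O, rt
Reagents that add atoms: none
Why: Heating opens the hydroxycyclobutenone by conrotatory 4π electrocyclic ring opening, which cleaves the temporary bond between the future C1 and C4; the hydroxyl rotates outward (donor torquoselectivity) and so places the 2-propenyl unit cis to the new ketene in 20. A 6π electrocyclization of this (Z)-dienylketene then joins the alkenyl CH2 terminus (C3) to the ketene carbon (C4), closing ring B as a six-membered ring while ring A regains aromaticity; enolization gives hydroquinone 21 and Ag2O dehydrogenates it to quinone 22. The closest known reaction type is the Moore rearrangement, the thermal ring expansion of 4-alkenyl-4-hydroxycyclobutenones and 2-alkenyl-2-hydroxybenzocyclobutenones to quinones. No stereocentre is created: both carbinol epimers of 19 converge, and the side-chain (S) centre lies outside the pericyclic array. The step needs regiochemical fidelity (side chain on C2 next to the carbonyl peri to the acyloxy group, C3–H next to the carbonyl peri to OMe), which is fixed by the connectivity of 19, and outward rotation of OH, which is intrinsic to the donor substituent.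

**Step 11**
Reactants: 22 the 8-pivaloyloxy quinone from step 10
Product: 23 8-hydroxy-5-methoxy-2-[(1S)-1-(tert-butyldimethylsilyloxy)-4-methylpent-3-en-1-yl]naphthalene-1,4-dione
Conditions: K2CO3 (1.5 equiv), MeOH, 0 °C, argon; AcOH quench
Reagents that add atoms: none
Why: Methanolysis of an activated aryl ester whose leaving group is an acidic peri-hydroxyquinone phenoxide; the phenoxide formed deactivates the quinone towards methoxide addition and the silyl ether is untouched.

**Step 12**
Reactants: 23 the 8-hydroxy quinone silyl ether from step 11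
Product: 24 8-hydroxy-2-[(1S)-1-hydroxy-4-methylpent-3-en-1-yl]-5-methoxynaphthalene-1,4-dione
Conditions: HF·pyridine, THF/pyridine, 0 °C → rt
Reagents that add atoms: none
Why: Fluoride-mediated desilylation under weakly acidic conditions that the quinone, the chelated phenol and the trisubstituted alkene should tolerate; the C–O bond at the stereocentre is not broken.

**Step 13**
Reactants: 24 8-hydroxy-2-[(1S)-1-hydroxy-4-methylpent-3-en-1-yl]-5-methoxynaphthalene-1,4-dione; 25 3-methylbut-2-enoic acid
Product: 26 (S)-1-(8-hydroxy-5-methoxy-1,4-dioxo-1,4-dihydronaphthalen-2-yl)-4-methylpent-3-en-1-yl 3-methylbut-2-enoate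
Conditions: DCC, DMAP (cat.), CH2Cl2, 0 °C → rt
Reagents that add atoms: none
Why: Steglich esterification acylates the secondary side-chain alcohol while the peri-phenol, hydrogen-bonded to the C1 carbonyl, stays free (the chemoselectivity known for acylation of alkannin and shikonin); configuration is retained since only the O–H bond is engaged.

**Compound list**
1 | 2-bromo-1,4-dimethoxybenzene | COc1ccc(OC)c(Br)c1 | starting material
2 | 1,1-diethoxyethene | C=C(OCC)OCC | starting material
3 | 3,6-dimethoxybenzyne | COC1=CC=C(OC)C#C1 | intermediate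
4 | 7,7-diethoxy-2,5-dimethoxybicyclo[4.2.0]octa-1,3,5-triene | CCOC1(OCC)Cc2c(OC)ccc(OC)c21 | intermediate
5 | 2,5-dimethoxybicyclo[4.2.0]octa-1,3,5-trien-7-one | COc1ccc(OC)c2c1CC2=O | intermediate
6 | 5-hydroxy-2-methoxybicyclo[4.2.0]octa-1,3,5-trien-7-one | COc1ccc(O)c2c1CC2=O | intermediate
7 | 2-methoxy-7-oxobicyclo[4.2.0]octa-1,3,5-trien-5-yl pivalate | COc1ccc(OC(=O)C(C)(C)C)c2c1CC2=O | intermediate
8 | 8,8-dibromo-2-methoxy-7-oxobicyclo[4.2.0]octa-1,3,5-trien-5-yl pivalate | COc1ccc(OC(=O)C(C)(C)C)c2c1C(Br)(Br)C2=O | intermediate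
9 | 2-methoxy-7,8-dioxobicyclo[4.2.0]octa-1,3,5-trien-5-yl pivalate | COc1ccc(OC(=O)C(C)(C)C)c2c1C(=O)C2=O | intermediate
10 | acrolein | C=CC=O | starting material
11 | 2,3-dibromopropanal | O=CC(Br)CBr | intermediate
12 | 2-bromoacrolein | C=C(Br)C=O | intermediate
13 | B-allyldiisopinocampheylborane from (+)-α-pinene | C=CCB([C@@H]1C[C@@H]2C[C@H]([C@H]1C)C2(C)C)[C@@H]1C[C@@H]2C[C@H]([C@H]1C)C2(C)C | starting material
14 | (S)-2-bromohexa-1,5-dien-3-ol | C=C(Br)[C@@H](O)CC=C | intermediate
15 | (S)-(2-bromohexa-1,5-dien-3-yloxy)(tert-butyl)dimethylsilane | C=C(Br)[C@@H](O[Si](C)(C)C(C)(C)C)CC=C | intermediate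
16 | 2-methylbut-2-ene | CC=C(C)C | starting material
17 | (S)-(2-bromo-6-methylhepta-1,5-dien-3-yloxy)(tert-butyl)dimethylsilane | C=C(Br)[C@@H](O[Si](C)(C)C(C)(C)C)CC=C(C)C | intermediate
18 | [(3S)-3-(tert-butyldimethylsilyloxy)-6-methylhepta-1,5-dien-2-yl]lithium | [Li]C(=C)[C@@H](O[Si](C)(C)C(C)(C)C)CC=C(C)C | intermediate
19 | 7-hydroxy-2-methoxy-8-oxo-7-[(3S)-3-(tert-butyldimethylsilyloxy)-6-methylhepta-1,5-dien-2-yl]bicyclo[4.2.0]octa-1,3,5-trien-5-yl pivalate (both C7 epimers) | COc1ccc(OC(=O)C(C)(C)C)c2c1C(=O)C2(O)C(=C)[C@@H](O[Si](C)(C)C(C)(C)C)CC=C(C)C | intermediate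
20 | dienylketene: 4-methoxy-3-(oxomethylidene)-2-[(Z)-hydroxy(alkenyl)methylidene]cyclohexa-4,6-dienyl pivalate with the (S) side chain | COC1=CC=C(OC(=O)C(C)(C)C)/C(=C(\O)C(=C)[C@@H](O[Si](C)(C)C(C)(C)C)CC=C(C)C)C1=C=O | intermediate
21 | 5-methoxy-8-(pivaloyloxy)-2-[(1S)-1-(tert-butyldimethylsilyloxy)-4-methylpent-3-en-1-yl]naphthalene-1,4-diol | COc1ccc(OC(=O)C(C)(C)C)c2c(O)c([C@@H](O[Si](C)(C)C(C)(C)C)CC=C(C)C)cc(O)c12 | intermediate
22 | 5-methoxy-8-(pivaloyloxy)-2-[(1S)-1-(tert-butyldimethylsilyloxy)-4-methylpent-3-en-1-yl]naphthalene-1,4-dione | COc1ccc(OC(=O)C(C)(C)C)c2c1C(=O)C=C([C@@H](O[Si](C)(C)C(C)(C)C)CC=C(C)C)C2=O | intermediate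
23 | 8-hydroxy-5-methoxy-2-[(1S)-1-(tert-butyldimethylsilyloxy)-4-methylpent-3-en-1-yl]naphthalene-1,4-dione | COc1ccc(O)c2c1C(=O)C=C([C@@H](O[Si](C)(C)C(C)(C)C)CC=C(C)C)C2=O | intermediate
24 | 8-hydroxy-2-[(1S)-1-hydroxy-4-methylpent-3-en-1-yl]-5-methoxynaphthalene-1,4-dione | COc1ccc(O)c2c1C(=O)C=C([C@@H](O)CC=C(C)C)C2=O | intermediate
25 | 3-methylbut-2-enoic acid | CC(C)=CC(=O)O | starting material
26 | (S)-1-(8-hydroxy-5-methoxy-1,4-dioxo-1,4-dihydronaphthalen-2-yl)-4-methylpent-3-en-1-yl 3-methylbut-2-enoate | COc1ccc(O)c2c1C(=O)C=C([C@H](CC=C(C)C)OC(=O)C=C(C)C)C2=O | target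

**Totals and risks**
Total step count: 13. Longest linear sequence: 9 steps (steps 1–4, then 9–13; equally steps 5–8, then 9–13).

Steps most likely to fail:

1. Step 9. The two carbonyl groups of 9 may be discriminated insufficiently, so that the organolithium also attacks the methoxy-side carbonyl, or it may attack the aryl pivalate. The fallback fixes the regiochemistry by masking. It sets out from 7: after dibromination to 8, the gem-dibromide would be solvolysed in methanol (AgO2CCF3, MeOH) instead of water. This should give 2,8,8-trimethoxy-7-oxobicyclo[4.2.0]octa-1,3,5-trien-5-yl pivalate F1, in which only the carbonyl next to the pivaloyloxy-bearing arene carbon is free. Alkenyllithium 18 would then add to that single ketone to give the ketal carbinol F2. Mild aqueous acid (oxalic acid, THF/H2O) would unmask the ketone and deliver 19, where the route is rejoined before step 10.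

2. Step 10. The dienylketene may be diverted (lactonisation through the carbinol oxygen if the hydroxyl rotates inward, or intermolecular trapping). The pivaloyl group may shift between the peri oxygens at the hydroquinone stage, or silanol may be lost thermally with erosion of the stereocentre. The fallback makes the same C3–C4 bond at low temperature and at a lower oxidation level. It sets out from 5 and alkenyllithium 18 (made from 17 as in step 9). Addition to the single ketone of 5 would give the lithium alkoxide of 7-[(3S)-3-(tert-butyldimethylsilyloxy)-6-methylhepta-1,5-dien-2-yl]-2,5-dimethoxybicyclo[4.2.0]octa-1,3,5-trien-7-ol F3. On warming to rt this should undergo oxy-anion-accelerated 4π opening and 6π closure to the tetralone 5,8-dimethoxy-2-[(1S)-1-(tert-butyldimethylsilyloxy)-4-methylpent-3-en-1-yl]-3,4-dihydronaphthalen-1(2H)-one F4. BCl3 (CH2Cl2, −78 °C) would cleave only the methoxy group peri to the ketone, through a six-membered chelate, to give the 8-hydroxy-5-methoxy tetralone F5. DDQ (dioxane, 80 °C) would aromatise it to 5-methoxy-2-[(1S)-1-(tert-butyldimethylsilyloxy)-4-methylpent-3-en-1-yl]naphthalene-1,8-diol F6. Teuber oxidation with Fremy's salt (KSO3)2NO (acetone/aqueous KH2PO4) at the free position para to the 1-hydroxyl would give 23, where the route is rejoined before step 12. This detour needs neither 9 nor a regioselective carbonyl addition.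

3. Step 2. Over-cleavage to the bis-phenol or Lewis-acid-induced opening of the strained ketone may occur. The fallback postpones the differentiation to the symmetric dione. It sets out from 5: Wohl–Ziegler dibromination would give 8,8-dibromo-2,5-dimethoxybicyclo[4.2.0]octa-1,3,5-trien-7-one F7, and silver-assisted hydrolysis would give 2,5-dimethoxybicyclo[4.2.0]octa-1,3,5-triene-7,8-dione F8. In F8 both methoxy groups are equivalent vinylogous esters. Nucleophilic mono-demethylation with MgI2 (toluene/Et2O, 60 °C; SN2 at methyl) should stop at 5-hydroxy-2-methoxybicyclo[4.2.0]octa-1,3,5-triene-7,8-dione F9, because the vinylogous carboxylate formed resists a second dealkylation. Pivaloylation as in step 3 then gives 9, where the route is rejoined before step 9.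

**Further compounds**
F1 | step 9 | 2,8,8-trimethoxy-7-oxobicyclo[4.2.0]octa-1,3,5-trien-5-yl pivalate | COc1ccc(OC(=O)C(C)(C)C)c2c1C(OC)(OC)C2=O
F2 | step 9 | 7-hydroxy-2,8,8-trimethoxy-7-[(3S)-3-(tert-butyldimethylsilyloxy)-6-methylhepta-1,5-dien-2-yl]bicyclo[4.2.0]octa-1,3,5-trien-5-yl pivalate | COc1ccc(OC(=O)C(C)(C)C)c2c1C(OC)(OC)C2(O)C(=C)[C@@H](O[Si](C)(C)C(C)(C)C)CC=C(C)C
F3 | step 10 | 7-[(3S)-3-(tert-butyldimethylsilyloxy)-6-methylhepta-1,5-dien-2-yl]-2,5-dimethoxybicyclo[4.2.0]octa-1,3,5-trien-7-ol | COc1ccc(OC)c2c1CC2(O)C(=C)[C@@H](O[Si](C)(C)C(C)(C)C)CC=C(C)C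
F4 | step 10 | 5,8-dimethoxy-2-[(1S)-1-(tert-butyldimethylsilyloxy)-4-methylpent-3-en-1-yl]-3,4-dihydronaphthalen-1(2H)-one | COc1ccc(OC)c2c1CCC([C@@H](O[Si](C)(C)C(C)(C)C)CC=C(C)C)C2=O
F5 | step 10 | 8-hydroxy-5-methoxy-2-[(1S)-1-(tert-butyldimethylsilyloxy)-4-methylpent-3-en-1-yl]-3,4-dihydronaphthalen-1(2H)-one | COc1ccc(O)c2c1CCC([C@@H](O[Si](C)(C)C(C)(C)C)CC=C(C)C)C2=O
F6 | step 10 | 5-methoxy-2-[(1S)-1-(tert-butyldimethylsilyloxy)-4-methylpent-3-en-1-yl]naphthalene-1,8-diol | COc1ccc(O)c2c(O)c([C@@H](O[Si](C)(C)C(C)(C)C)CC=C(C)C)ccc12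
F7 | step 2 | 8,8-dibromo-2,5-dimethoxybicyclo[4.2.0]octa-1,3,5-trien-7-one | COc1ccc(OC)c2c1C(Br)(Br)C2=O
F8 | step 2 | 2,5-dimethoxybicyclo[4.2.0]octa-1,3,5-triene-7,8-dione | COc1ccc(OC)c2c1C(=O)C2=O
F9 | step 2 | 5-hydroxy-2-methoxybicyclo[4.2.0]octa-1,3,5-triene-7,8-dione | COc1ccc(O)c2c1C(=O)C2=O
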